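The route rests on cutting the cis C3=C4 double bond of the 2H-pyran ring. Because this olefin sits in a six-membered ring between the fully substituted, oxygen-bearing C2 and the ring-fusion carbon C4a, both of its carbons can be brought in as terminal vinyl groups, and a ruthenium-catalysed ring-closing metathesis then closes the pyran in one operation; the only other alkene, the exocyclic methylidene of the cyclohexane, is too hindered to interfere. The precursor is a hydroquinone-level 2-vinylphenyl tertiary allyl ether, made by palladium-catalysed asymmetric allylic etherification of a symmetric dihydroxybenzaldehyde with a cyclofarnesyl-type carbonate whose ring stereocentres come from an octalone opened by Eschenmoser–Tanabe fragmentation. Phenol oxidation finishes the quinone.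

Key step: step 13

Assumption: the (S)-amine is taken to give the (R)-quaternary centre as in the 2-methylcyclohexanone series; for the E-configured 3,3-disubstituted allyl carbonate the ligand enantiomer that leads to the (S)-ether should be assigned by a test on geranyl methyl carbonate (correlation with linalool).

Step 1
Reactants: 1 2,6-dimethylcyclohexanone (commercial cis/trans mixture); 2 (S)-1-phenylethylamine
Product: 3 N-[(1S)-1-phenylethyl]-2,6-dimethylcyclohexan-1-imine (ring methyl centres as a mixture)
Conditions: p-TsOH (cat.), toluene, reflux, Dean–Stark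
Reagents that add atoms: (S)-1-phenylethylamine (2), C[C@H](N)c1ccccc1
Why: Acid-catalysed imine formation with azeotropic removal of water; the ring methyl centres stay a mixture because they equilibrate through the enamine tautomers.

Step 2
Reactants: 3 the imine; 4 methyl vinyl ketone
Product: 6 (2R)-2,6-dimethyl-2-(3-oxobutyl)cyclohexan-1-one (C6 epimers), via Michael-adduct imine 5 (not isolated)
Conditions: methyl vinyl ketone (1.2 equiv), THF, rt to 40 °C; then 20% aq. AcOH, rt
Reagents that add atoms: methyl vinyl ketone (4), C=CC(C)=O; water, O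
Why: Michael addition of a chiral imine through its secondary enamine tautomer (aza-ene-type transition state with internal N–H transfer) should occur at the substituted α-carbon on the face away from the phenyl group of the (S)-auxiliary and so set the (R)-quaternary centre, after which mild acid hydrolysis releases the 1,5-diketone and the auxiliary; C6 is not yet controlled.

Step 3
Reactants: 6 the diketone
Product: 8 (4aR,8R)-4a,8-dimethyl-4,4a,5,6,7,8-hexahydronaphthalen-2(3H)-one, via bicyclic ketol 7 (not isolated)
Conditions: NaOMe (1 equiv), MeOH, 60 °C, until the epimer ratio no longer changes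
Reagents that add atoms: none
Why: Intramolecular aldol condensation (second stage of a Robinson annulation) closes ring A, and under these equilibrating conditions C8 should epimerise through the extended dienolate to the isomer with the 8-methyl equatorial and trans to the axial angular methyl (the bicyclic counterpart of the 6β-to-6α-methyl epimerisation of Δ4-3-ketosteroids); the minor epimer should be separable by chromatography and can be resubmitted.

Step 4
Reactants: 8 the octalone
Product: 9 (4aR,8R)-1,8a-epoxy-4a,8-dimethyloctahydronaphthalen-2(1H)-one (oxirane configuration not assigned)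
Conditions: 30% H2O2, NaOH (aq.), MeOH, 0 °C to rt
Reagents that add atoms: hydrogen peroxide, OO
Why: Weitz–Scheffer nucleophilic epoxidation of the enone; either oxirane face serves the next step, and C8 is already the thermodynamic epimer so the base does no harm.

Step 5
Reactants: 9 the epoxy ketone
Product: 11 (2R,6R)-2-(but-3-yn-1-yl)-2,6-dimethylcyclohexan-1-one, via epoxy tosylhydrazone 10 (not isolated)
Conditions: TsNHNH2 (1.05 equiv), AcOH/CH2Cl2 (1:1), −20 °C to rt; neutral work-up
Reagents that add atoms: none
Why: Eschenmoser–Tanabe fragmentation: the tosylhydrazone opens the oxirane to an alkoxy diazene that fragments with loss of N2 and sulfinate, cleaving the former enone C1–C8a bond to unveil the ring ketone and a terminal butynyl chain while both ring stereocentres stay untouched (weakly acidic conditions avoid enolisation at C6).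

Step 6
Reactants: 11 the alkynyl ketone
Product: 12 (1R,3R)-1-(but-3-yn-1-yl)-1,3-dimethyl-2-methylidenecyclohexane
Conditions: Zn, CH2Br2, TiCl4 (preformed reagent), THF/CH2Cl2, 0 °C to rt
Reagents that add atoms: dibromomethane, BrCBr
Why: Lombardo methylenation with a non-basic zinc/titanium methylene reagent converts hindered, enolisable ketones to methylidene compounds without epimerising the α-centre, which matters because the two C6 epimers of the monocyclic ketone are of similar energy.

Step 7
Reactants: 12 the enyne
Product: 14 (2E)-5-[(1R,3R)-1,3-dimethyl-2-methylidenecyclohexyl]-3-methylpent-2-en-1-ol, via alkenyldimethylalane 13 (not isolated)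
Conditions: Me3Al (3 equiv), Cp2ZrCl2 (0.3 equiv), CH2Cl2, 0 °C to rt; then (CH2O)n, THF, 0 °C to rt; Rochelle salt work-up
Reagents that add atoms: trimethylaluminium, C[Al](C)C; paraformaldehyde (as formaldehyde), C=O
Why: Negishi zirconium-catalysed carboalumination adds methyl and aluminium syn across the terminal alkyne with aluminium at the terminus, and trapping of the alkenylalane with formaldehyde with retention fixes the E-trisubstituted allylic alcohol; the hindered 1,1-disubstituted methylidene should not react.

Step 8
Reactants: 14 the allylic alcohol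
Product: 15 (2E)-5-[(1R,3R)-1,3-dimethyl-2-methylidenecyclohexyl]-3-methylpent-2-en-1-yl methyl carbonate
Conditions: ClCO2Me, pyridine, CH2Cl2, 0 °C
Reagents that add atoms: methyl chloroformate, COC(=O)Cl
Why: Acylation of the primary allylic alcohol (carbonate formation) installs the ionisable leaving group for the allylic substitution.

Step 9
Reactants: 16 1,2,4,5-tetramethoxybenzene
Product: 18 2,3,5,6-tetramethoxybenzaldehyde, via aryllithium 17 (not isolated)
Conditions: n-BuLi, TMEDA, THF, 0 °C to rt; DMF, −78 °C to rt; H2O
Reagents that add atoms: N,N-dimethylformamide, CN(C)C=O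
Why: Directed ortho-lithiation between two methoxy groups followed by formylation; the two free ring positions are equivalent, so only one aldehyde can form.

Step 10
Reactants: 18 the tetramethoxy aldehyde
Product: 19 2,6-dihydroxy-3,5-dimethoxybenzaldehyde
Conditions: AlCl3 (4 equiv), CH2Cl2, 0 °C to rt; then 1 M HCl
Reagents that add atoms: none
Why: Chelation-controlled Lewis-acid demethylation: aluminium bound to the formyl oxygen should cleave the two methyl ethers ortho to the aldehyde and leave the two meta ethers, giving the symmetric diphenol.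

Step 11
Reactants: 15 the allylic carbonate; 19 the diphenol (2 equiv)
Product: 20 2-{[(3S)-5-[(1R,3R)-1,3-dimethyl-2-methylidenecyclohexyl]-3-methylpent-1-en-3-yl]oxy}-6-hydroxy-3,5-dimethoxybenzaldehyde
Conditions: Pd2(dba)3·CHCl3 (2.5 mol%), DACH-phenyl Trost ligand (7.5 mol%, the enantiomer that furnishes the (S)-ether), CH2Cl2, rt
Reagents that add atoms: 2,6-dihydroxy-3,5-dimethoxybenzaldehyde (19), O=Cc1c(O)c(OC)cc(OC)c1O
Why: Tsuji–Trost asymmetric allylic etherification: ionisation of the E-carbonate gives a π-allylpalladium complex that the phenoxide should attack at the more substituted terminus inside the chiral pocket of the ligand, setting the (S)-tertiary ether centre under catalyst control, while the excess of symmetric diphenol and hydrogen bonding of the second hydroxyl to the formyl group hold the reaction at mono-etherification.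

Step 12
Reactants: 20 the ether aldehyde
Product: 21 2-ethenyl-3-{[(3S)-5-[(1R,3R)-1,3-dimethyl-2-methylidenecyclohexyl]-3-methylpent-1-en-3-yl]oxy}-4,6-dimethoxyphenol
Conditions: Ph3PCH3Br (3.5 equiv), KOtBu (3.3 equiv), THF, 0 °C to rt
Reagents that add atoms: methyltriphenylphosphonium bromide, C[P+](c1ccccc1)(c1ccccc1)c1ccccc1.[Br-]
Why: Wittig methylenation; the first equivalent of ylide deprotonates the phenol and the excess converts the aldehyde to the styrene, under conditions that leave the quaternary allylic ether untouched.

Step 13
Reactants: 21 the diene phenol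
Product: 22 (2S)-2-{2-[(1R,3R)-1,3-dimethyl-2-methylidenecyclohexyl]ethyl}-6,8-dimethoxy-2-methyl-2H-chromen-5-ol
Conditions: second-generation Grubbs catalyst (H2IMes)(PCy3)Cl2Ru=CHPh (5 mol%), CH2Cl2 (5 mM), 40 °C, argon purge
Reagents that add atoms: none
Why: The Ru alkylidene loads onto one of the two monosubstituted vinyl groups with loss of ethene, and intramolecular [2+2] cycloaddition onto the other vinyl group followed by cycloreversion releases the chromene and Ru=CH2, the escape of ethene making the sequence irreversible. The closest known reaction type is ring-closing olefin metathesis of 2-vinylphenyl allyl ethers to 2H-chromenes. One ring is closed, the six-membered pyran ring, by ring-closing metathesis between C4 (the styrene carbon) and C3 (the vinyl carbon on C2), so the new C3=C4 bond is necessarily cis. No stereocentre is created, and the (S)-centre at C2 is quaternary, so it offers no hydrogen through which a ruthenium hydride could isomerise or epimerise it. The selectivity needed is chemoselectivity among three alkenes and ring closure over intermolecular metathesis: the 1,1-disubstituted methylidene is flanked by a quaternary carbon and a methine and should not engage the catalyst, and the gem-disubstituted C2 together with high dilution favours six-ring closure.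

Step 14
Reactants: 22 the chromenol
Product: 23 metachromin E, (2S)-2-{2-[(1R,3R)-1,3-dimethyl-2-methylidenecyclohexyl]ethyl}-6-methoxy-2-methyl-2H-chromene-5,8-dione
Conditions: PhI(OAc)2 (1.1 equiv), MeCN/H2O (4:1), 0 °C
Reagents that add atoms: water, O
Why: Oxidation of a 4-methoxyphenol by the trivalent iodine reagent: the aryloxy-iodane collapses with attack of water at C8, para to the hydroxyl, and loss of methanol from the hemiketal should give the 5,8-quinone while the C6 methoxy group, the chromene double bond and the methylidene are retained.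

Compound list
1 | 2,6-dimethylcyclohexanone (cis/trans mixture) | CC1CCCC(C)C1=O | starting material
2 | (S)-1-phenylethylamine | C[C@H](N)c1ccccc1 | starting material
3 | N-[(1S)-1-phenylethyl]-2,6-dimethylcyclohexan-1-imine (ring centres as a mixture) | CC1CCCC(C)C1=N[C@@H](C)c1ccccc1 | intermediate
4 | methyl vinyl ketone | C=CC(C)=O | starting material
5 | Michael-adduct imine, 4-[(1R)-1,3-dimethyl-2-{[(1S)-1-phenylethyl]imino}cyclohexyl]butan-2-one (not isolated) | CC(=O)CC[C@@]1(C)CCCC(C)C1=N[C@@H](C)c1ccccc1 | intermediate
6 | (2R)-2,6-dimethyl-2-(3-oxobutyl)cyclohexan-1-one (C6 epimers) | CC(=O)CC[C@@]1(C)CCCC(C)C1=O | intermediate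
7 | bicyclic ketol, (4aR)-8a-hydroxy-4a,8-dimethyloctahydronaphthalen-2(1H)-one (C8 and C8a not assigned; not isolated) | O=C1CC[C@@]2(C)CCCC(C)C2(O)C1 | intermediate
8 | (4aR,8R)-4a,8-dimethyl-4,4a,5,6,7,8-hexahydronaphthalen-2(3H)-one | O=C1C=C2[C@H](C)CCC[C@]2(C)CC1 | intermediate
9 | (4aR,8R)-1,8a-epoxy-4a,8-dimethyloctahydronaphthalen-2(1H)-one (oxirane configuration not assigned) | O=C1CC[C@@]2(C)CCC[C@@H](C)C23OC13 | intermediate
10 | tosylhydrazone of 9 (not isolated) | Cc1ccc(cc1)S(=O)(=O)NN=C1CC[C@@]2(C)CCC[C@@H](C)C23OC13 | intermediate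
11 | (2R,6R)-2-(but-3-yn-1-yl)-2,6-dimethylcyclohexan-1-one | O=C1[C@H](C)CCC[C@]1(C)CCC#C | intermediate
12 | (1R,3R)-1-(but-3-yn-1-yl)-1,3-dimethyl-2-methylidenecyclohexane | C=C1[C@H](C)CCC[C@]1(C)CCC#C | intermediate
13 | [(1E)-4-[(1R,3R)-1,3-dimethyl-2-methylidenecyclohexyl]-2-methylbut-1-en-1-yl]dimethylalane (not isolated) | C=C1[C@H](C)CCC[C@]1(C)CC/C(C)=C/[Al](C)C | intermediate
14 | (2E)-5-[(1R,3R)-1,3-dimethyl-2-methylidenecyclohexyl]-3-methylpent-2-en-1-ol | C=C1[C@H](C)CCC[C@]1(C)CC/C(C)=C/CO | intermediate
15 | (2E)-5-[(1R,3R)-1,3-dimethyl-2-methylidenecyclohexyl]-3-methylpent-2-en-1-yl methyl carbonate | C=C1[C@H](C)CCC[C@]1(C)CC/C(C)=C/COC(=O)OC | intermediate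
16 | 1,2,4,5-tetramethoxybenzene | COc1cc(OC)c(OC)cc1OC | starting material
17 | 2,3,5,6-tetramethoxyphenyllithium (not isolated) | [Li]c1c(OC)c(OC)cc(OC)c1OC | intermediate
18 | 2,3,5,6-tetramethoxybenzaldehyde | O=Cc1c(OC)c(OC)cc(OC)c1OC | intermediate
19 | 2,6-dihydroxy-3,5-dimethoxybenzaldehyde | O=Cc1c(O)c(OC)cc(OC)c1O | intermediate
20 | 2-{[(3S)-5-[(1R,3R)-1,3-dimethyl-2-methylidenecyclohexyl]-3-methylpent-1-en-3-yl]oxy}-6-hydroxy-3,5-dimethoxybenzaldehyde | C=C1[C@H](C)CCC[C@]1(C)CC[C@@](C)(C=C)Oc1c(C=O)c(O)c(OC)cc1OC | intermediate
21 | 2-ethenyl-3-{[(3S)-5-[(1R,3R)-1,3-dimethyl-2-methylidenecyclohexyl]-3-methylpent-1-en-3-yl]oxy}-4,6-dimethoxyphenol | C=C1[C@H](C)CCC[C@]1(C)CC[C@@](C)(C=C)Oc1c(C=C)c(O)c(OC)cc1OC | intermediate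
22 | (2S)-2-{2-[(1R,3R)-1,3-dimethyl-2-methylidenecyclohexyl]ethyl}-6,8-dimethoxy-2-methyl-2H-chromen-5-ol | C=C1[C@H](C)CCC[C@]1(C)CC[C@@]1(C)C=Cc2c(O1)c(OC)cc(OC)c2O | intermediate
23 | metachromin E | C=C1[C@H](C)CCC[C@]1(C)CC[C@@]1(C)C=CC2=C(O1)C(=O)C=C(OC)C2=O | target

Total step count: 14. Longest linear sequence: 12 steps (steps 1 to 8, then 11 to 14); the arene branch is steps 9 and 10.

Steps most likely to fail

Step 11. Attack of the doubly ortho-substituted phenoxide at the tertiary allyl terminus may be too slow, so that formation of the linear ether, re-ionisation of the product with erosion of enantiopurity, or a second etherification take over. The fallback sets out from 12 and 19 and returns at 20. Gold-catalysed hydration of the alkyne of 12 (Ph3PAuNTf2 cat., MeOH/H2O, rt) would give the methyl ketone F1. Addition of ethynylmagnesium bromide (THF, 0 °C) would give the tertiary propargylic alcohol F2 as both carbinol epimers, and n-BuLi then ClCO2Me (THF, −78 °C) would give its methyl carbonate F3. Copper-catalysed propargylic etherification of 19 (CuCl2·2H2O cat., DBU, MeCN, 0 °C) would give the aryl propargyl ether F4. Semihydrogenation (H2, Pd/CaCO3 poisoned with Pb(OAc)2, quinoline, EtOAc) would give 20 together with its epimer at the ether carbon F5, to be removed by preparative HPLC. Stereocontrol at this centre is given up in exchange for a dependable C–O bond formation.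

Step 10. Ether cleavage may not stop at the two methoxy groups that flank the formyl group: the aluminium phenoxide formed first can direct cleavage of the neighbouring meta ether, or the second ortho ether may resist. The fallback sets out from 18 and returns at 23. Mono-demethylation with BCl3 (1.1 equiv, CH2Cl2, −10 °C) would give 2-hydroxy-3,5,6-trimethoxybenzaldehyde F6. The same palladium-catalysed etherification with 15 would give the trimethoxy ether aldehyde F7, Wittig methylenation would give the trimethoxy styrene F8, and the same ring-closing metathesis would give the 5,6,8-trimethoxychromene F9. Oxidative demethylation with (NH4)2Ce(NO3)6 (MeCN/H2O, 0 °C) would then give 23; the p-quinone across C5 and C8 is expected, with ring-opening across C6 and C8a as the competing path.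

Step 6. Lewis-acid-mediated enolisation may epimerise C6, the acidic alkyne C–H may consume the methylene reagent, or the hindered carbonyl may not react. The fallback sets out from 11 and returns at 12 by a two-stage Peterson olefination. Addition of Me3SiCH2Li/CeCl3 (3 equiv, THF, −78 °C), a weakly basic organocerium reagent, would give the β-hydroxysilane F10, and elimination with KH (THF, 0 °C to rt) would give 12.

Further compounds
F1 | step 11 | 4-[(1R,3R)-1,3-dimethyl-2-methylidenecyclohexyl]butan-2-one | C=C1[C@H](C)CCC[C@]1(C)CCC(C)=O
F2 | step 11 | 5-[(1R,3R)-1,3-dimethyl-2-methylidenecyclohexyl]-3-methylpent-1-yn-3-ol (both carbinol epimers) | C=C1[C@H](C)CCC[C@]1(C)CCC(C)(O)C#C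
F3 | step 11 | 5-[(1R,3R)-1,3-dimethyl-2-methylidenecyclohexyl]-3-methylpent-1-yn-3-yl methyl carbonate (both epimers) | C=C1[C@H](C)CCC[C@]1(C)CCC(C)(OC(=O)OC)C#C
F4 | step 11 | 2-{[5-[(1R,3R)-1,3-dimethyl-2-methylidenecyclohexyl]-3-methylpent-1-yn-3-yl]oxy}-6-hydroxy-3,5-dimethoxybenzaldehyde (both epimers) | C=C1[C@H](C)CCC[C@]1(C)CCC(C)(C#C)Oc1c(C=O)c(O)c(OC)cc1OC
F5 | step 11 | 2-{[(3R)-5-[(1R,3R)-1,3-dimethyl-2-methylidenecyclohexyl]-3-methylpent-1-en-3-yl]oxy}-6-hydroxy-3,5-dimethoxybenzaldehyde (epimer of 20) | C=C1[C@H](C)CCC[C@]1(C)CC[C@](C)(C=C)Oc1c(C=O)c(O)c(OC)cc1OC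
F6 | step 10 | 2-hydroxy-3,5,6-trimethoxybenzaldehyde | O=Cc1c(O)c(OC)cc(OC)c1OC
F7 | step 10 | 2-{[(3S)-5-[(1R,3R)-1,3-dimethyl-2-methylidenecyclohexyl]-3-methylpent-1-en-3-yl]oxy}-3,5,6-trimethoxybenzaldehyde | C=C1[C@H](C)CCC[C@]1(C)CC[C@@](C)(C=C)Oc1c(C=O)c(OC)c(OC)cc1OC
F8 | step 10 | 3-ethenyl-2-{[(3S)-5-[(1R,3R)-1,3-dimethyl-2-methylidenecyclohexyl]-3-methylpent-1-en-3-yl]oxy}-1,4,5-trimethoxybenzene | C=C1[C@H](C)CCC[C@]1(C)CC[C@@](C)(C=C)Oc1c(C=C)c(OC)c(OC)cc1OC
F9 | step 10 | (2S)-2-{2-[(1R,3R)-1,3-dimethyl-2-methylidenecyclohexyl]ethyl}-5,6,8-trimethoxy-2-methyl-2H-chromene | C=C1[C@H](C)CCC[C@]1(C)CC[C@@]1(C)C=Cc2c(O1)c(OC)cc(OC)c2OC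
F10 | step 6 | (2R,6R)-2-(but-3-yn-1-yl)-2,6-dimethyl-1-[(trimethylsilyl)methyl]cyclohexan-1-ol (carbinol configuration not assigned) | C[Si](C)(C)CC1(O)[C@H](C)CCC[C@]1(C)CCC#C
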